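The target at 6.0 h was what I had to reckon, in the five flasks of one recipe that differ in concentration of electrophile.

| flask | electrophile | free base | protonated nucleophile | scavenger | remark | time |
|---|---|---|---|---|---|---|
| east | 0.051 M | 1.5 equiv | 1.1 equiv | 0.50 equiv | run made earlier |  |
| south | 0.71 M | 1.5 equiv | 1.1 equiv | 0.50 equiv | run made earlier |  |
| spring | 0.050 M | 1.50 equiv | 1.10 equiv | 0.500 equiv |  | 6.0 h |
| midnight | 0.040 M | 1.50 equiv | 1.10 equiv | 0.500 equiv |  | 6.0 h |
| dawn | 0.60 M | 1.50 equiv | 1.10 equiv | 0.500 equiv |  | 6.0 h |
| winter | 0.30 M | 1.50 equiv | 1.10 equiv | 0.500 equiv |  | 6.0 h |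
| dusk | 0.14 M | 1.50 equiv | 1.10 equiv | 0.500 equiv |  | 6.0 h |

| run | time / h | target / % | electrophile / % |
|---|---|---|---|
| east | 0.500 | 0.6 | 98.8 |
| east | 0.667 | 4.3 | 97.4 |
| east | 1.00 | 4.0 | 95.0 |
| east | 1.50 | 6.2 | 96.2 |
| east | 2.50 | 8.8 | 92.0 |
| east | 4.00 | 15.9 | 84.3 |
| east | 6.00 | 20.6 | 77.8 |
| south | 0.833 | 26.6 | 67.4 |
| south | 1.50 | 34.6 | 55.7 |
| south | 2.50 | 39.8 | 45.4 |
| south | 3.00 | 41.1 | 42.0 |
| south | 4.00 | 40.4 | 37.5 |
| south | 5.00 | 43.2 | 35.6 |
| south | 6.00 | 42.8 | 33.9 |

(scatter of a reading: 1 percentage point)

- all flasks from highest to lowest amount of target, in percent of the electrophile charged, at 6.0 h (spring / midnight / dawn / winter / dusk)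
- the amount of target, in percent of the electrophile charged of the flask you put first, at 6.0 h
- the amount of target, in percent of the electrophile charged of the flask you put last, at 6.0 h

- what was read earlier has a scatter of 1 percentage point, one standard deviation

I let y be the fraction of electrophile turned, to whatever end, and took the electrophile and its partner to fall together, one for one, with the rate of y equal to κc times the square of what was left, where c is the starting concentration of electrophile. This integrates in closed form to y = D/(1 + D), with dose D = κct. The east run's electrophile at 6.00 h gave the second-order constant κ, the rate constant per unit concentration of electrophile, 0.933 /M/h. The south run's electrophile at 0.833 h gave 0.818 /M/h, at a concentration 13.9 times higher, so I trusted the form.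

Target cannot exceed what is turned, so for midnight y, reckoned from the electrophile lost in east, gave my estimate of the bound from above, 18.3 %. From east to south, target at 6.00 h rose only by a factor 2.08, so the curve bends downward, and I took the straight line through the origin and the east reading as the bound from below, 16.2 %. Both carry the east reading's scatter. I ranked the flasks by concentration, dawn first, and set dawn near south's 42.8 %.

The forecast gave winter > dawn > dusk > spring > midnight, with 45 % and 16.5 %, the latter inside my bracket, and said “That ranking is a close call”. The flasks gave dawn > winter > dusk > spring > midnight, with 42.2 % and 16.4 %.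

    acid set free + free base ⇌ idle adduct, settled at all times (K = 2.08 /M)
    acid set free + scavenger → scavenged by-product (k = 0.900 /M/min)
    acid set free + free base ⇌ salt of the base, settled at all times (K = 2400 /M)
    nucleophile + target → over-reaction product (k = 0.0117 /M/min)
    nucleophile + acid set free ⇌ protonated nucleophile, settled at all times (K = 210 /M)
    electrophile + nucleophile → acid set free + target (k = 0.0157 /M/min)

In midnight the half-life of electrophile by the main step was 24 h at 6.00 h, longer than the flask's time, with my 1/(κc) of 26.8 h beside it. The half-life of nucleophile by over-reaction, 12 d at 2.69 h, was much longer than its 22 h by the main step at 6.00 h, and over-reaction product stood at 1.26 %. Left until 25 h, midnight has a dose of 0.933, so y is 48.3 %, and that flask held 54.1 % electrophile, 36.0 % target and 9.92 % over-reaction product.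

Readings and results are calculated with made-up constants, noise included.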